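All runs stem from a simulated flask for substances that don't exist; noise was put on by code.

Late in the violet run, at 25.0 s, the substrate reads 0 % and the target 59 %, so 41.0 % of the substrate left by some other path.

- violet: substrate 0.0010 M; solid reagent 1.2 equiv; free catalyst 0.4 mol%; run made earlier
- flask: substrate 0.0010 M; solid reagent 1.20 equiv; free catalyst 0.2 mol%; time 2.0 min

violet run (percent of the substrate charged)

| time / s | target / % | substrate / % |
|---|---|---|
| 10.0 | 43 | 22 |
| 15.0 | 57 | 3 |
| 25.0 | 59 | 0 |

(scatter of a reading: 2 percentage points)

- solid, in amounts per volume of the solution: solid reagent
- the numbers in the tables scatter with a standard deviation of 2 percentage points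
- at the start none of the solid reagent is in solution
- partner is what solid reagent becomes in solution
- no earlier run changes the charge of free catalyst; that part of a forecast is a guess

1. the target standing at 2.0 min, as a percentage of the substrate charged
2. concentration of partner in solution at 2.0 min, in percent of saturation

Two amounts matter: what becomes target and what is lost elsewhere. The violet run gives 1.44 for S, the target made over the substrate lost elsewhere, a selectivity factor. The final target, as a share of the substrate charged, is then S over one plus S. Taken in pieces, S reads 1.23 up to 10.0 s and 2.80 from there to 15.0 s, so the loss seems to fade faster as substrate falls.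

This flask has half the violet loading, and no run tests that, so I guess. If dissolving solid paces the target path, S stays at 1.44. If catalyst paces it, S falls to 0.720. I take the middle, S scaling with the root of the loading, which gives 1.02 and 50.4 % target.

The forecast says 56 % (41 % to 71 %), above my number, and its ground is that “the substrate is still gone well before 2 min”. For partner it says 95 % of saturation (45 % to 100 %).

The flask gives 54.1 % target at 2.0 min, and partner at >99.9 % of saturation.

    partner + free catalyst → catalyst intermediate A (k = 1.90 × 10⁵ M⁻¹ s⁻¹)
    catalyst intermediate A → catalyst intermediate B (k = 220 s⁻¹)
    substrate + catalyst intermediate B → catalyst intermediate C (k = 1.10 × 10⁵ M⁻¹ s⁻¹)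
    catalyst intermediate C → free catalyst + target (k = 180 s⁻¹)
    solid reagent ⇌ partner, rate k5*(cs5 - [partner]) while solid is left; crystals form when [partner] > cs5 (solubility = 0.560 mM, k = 0.110 s⁻¹)
    2 substrate → self-condensation product (k = 55.0 M⁻¹ s⁻¹)

In this flask S is 1.18. The lost substrate goes to self-condensation product: without that step the flask gives 100 % target, not 54.1 %. The root rule, carried from the violet S of 1.44 to a neighbour flask with a loading of 0.05 mol%, gives S = 0.509 and 33.7 % target. That neighbour gives 35.2 % target, with self-condensation product at 64.7 %.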